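The route disconnects the tetrahydrofuran at C2–C3 and C4–CH2Ar by treating C3 and C4 as the β- and α-carbons of a chiral γ-alkoxybutenolide. C3 carries C2 with ring B and C4 carries the ring A benzyl group. The acetal carbon becomes the C3 hydroxymethyl group and the lactone carbonyl becomes C5. One three-component operation adds the ring B aryl dithiane anion to (5R)-5-menthyloxyfuran-2(5H)-one and benzylates the enolate with the ring A bromide, forming both bonds and the C3 and C4 stereocentres. The precursors are the menthyloxybutenolide, an O-allyl ring B dithiane and an O-TIPS ring A benzyl bromide. The threo glycerol aryl ether with ring C is attached last by an auxiliary-controlled glycolate aldol.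

Key step: step 7

Assumption: 4-(allyloxy)-3-methoxybenzaldehyde and (R)-4-benzyl-3-(chloroacetyl)oxazolidin-2-one are taken as purchasable; the oxolane is numbered O1, C2 (ring B aryl), C3 (CH2OH), C4 (ring A benzyl), C5, and ring C is the guaiacyl group on carbinol carbon C7'' next to the aryloxy carbon C8''.

Step 1
Reactants: 1 furfural
Product: 2 5-hydroxyfuran-2(5H)-one (racemic)
Conditions: O2, hν (visible), rose bengal (C20H2Cl4I4Na2O5, cat.), MeOH, rt
Reagents that add atoms: oxygen, O=O
Why: Sensitised photo-oxygenation: singlet oxygen adds [4+2] across the furan diene and methanolysis expels the formyl carbon as methyl formate, leaving the racemic hydroxybutenolide.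

Step 2
Reactants: 2 5-hydroxyfuran-2(5H)-one; 3 (−)-menthol
Product: 5 (5R)-5-[(1R,2S,5R)-menthyloxy]furan-2(5H)-one, via 5S acetal epimer 4 (not isolated)
Conditions: TsOH·H2O (cat.), toluene, reflux, Dean–Stark; crystallise from petroleum ether, −20 °C; mother liquor re-equilibrated with TsOH·H2O and crystallised again
Reagents that add atoms: none
Why: Acid-catalysed acetal exchange at the hemiacetal carbon gives both C5 epimers, which interconvert under the acid, so crystallisation of the less soluble (5R) epimer and re-equilibration of the (5S) epimer 4 in the mother liquor set the acetal stereocentre with the menthyl group as the resolving element.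

Step 3
Reactants: 6 4-(allyloxy)-3-methoxybenzaldehyde; 7 propane-1,3-dithiol
Product: 8 2-[4-(allyloxy)-3-methoxyphenyl]-1,3-dithiane
Conditions: BF3·OEt2 (cat.), CH2Cl2, 0 °C → rt
Reagents that add atoms: none
Why: Lewis-acid-catalysed dithioacetalisation of an aryl aldehyde, to which the allyl ether is inert.

Step 4
Reactants: 9 vanillin
Product: 10 3-methoxy-4-(triisopropylsilyloxy)benzaldehyde
Conditions: TIPSCl, imidazole, DMF, rt
Reagents that add atoms: triisopropylsilyl chloride, CC(C)[Si](Cl)(C(C)C)C(C)C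
Why: Imidazole-promoted O-silylation of the phenol; the bulky silyl group is chosen to outlast organolithium, hydride and mild acid.

Step 5
Reactants: 10 3-methoxy-4-(triisopropylsilyloxy)benzaldehyde
Product: 11 [3-methoxy-4-(triisopropylsilyloxy)phenyl]methanol
Conditions: NaBH4, MeOH/THF, 0 °C
Reagents that add atoms: none
Why: Borohydride reduction of an aryl aldehyde, fast at 0 °C and harmless to the aryl silyl ether.

Step 6
Reactants: 11 [3-methoxy-4-(triisopropylsilyloxy)phenyl]methanol
Product: 12 3-methoxy-4-(triisopropylsilyloxy)benzyl bromide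
Conditions: PBr3, Et2O, 0 °C; used at once
Reagents that add atoms: phosphorus tribromide, BrP(Br)Br
Why: PBr3 activates the electron-rich benzylic hydroxyl and bromide displaces it (nucleophilic substitution) under cold, non-aqueous conditions that spare the silyl ether; the bromide is used without storage.

Step 7
Reactants: 5 (5R)-5-[(1R,2S,5R)-menthyloxy]furan-2(5H)-one; 8 2-[4-(allyloxy)-3-methoxyphenyl]-1,3-dithiane; 12 3-methoxy-4-(triisopropylsilyloxy)benzyl bromide
Product: 15 (3R,4R,5R)-4-{2-[4-(allyloxy)-3-methoxyphenyl]-1,3-dithian-2-yl}-3-[3-methoxy-4-(triisopropylsilyloxy)benzyl]-5-[(1R,2S,5R)-menthyloxy]dihydrofuran-2(3H)-one, via lithiated dithiane 13 (not isolated), via lithium enolate 14 (not isolated)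
Conditions: 8, n-BuLi, THF, −78 → −30 °C; then 5, −78 °C; then 12, DMPU, −78 → −20 °C; NH4Cl (aq)
Reagents that add atoms: none
Why: Deprotonation of 8 gives the sulfur-stabilised benzylic anion 13, a soft acyl-anion equivalent that adds 1,4 to butenolide 5 at lactone C4 and not to the carbonyl, and the lithium enolate 14 so formed is C-benzylated by 12 in an SN2 reaction once DMPU has loosened its aggregates. The closest known reaction type is the tandem Michael addition–enolate alkylation of 5-alkoxyfuran-2(5H)-ones with lithiated aryl dithianes and benzyl halides. No ring is closed. Lactone C4 (oxolane C3) is controlled by the C5 acetal centre, whose menthyloxy group shields one face of the flat butenolide so that the anion enters anti to it; lactone C3 (oxolane C4) is controlled by the new, very bulky dithianyl group, which sends the bromide to the opposite face, giving the trans,trans lactone. The step needs conjugate over carbonyl addition, C- over O-alkylation and two anti facial selections, which the delocalised aryl dithiane anion, the soft benzylic bromide and the neighbouring substituents on the five-membered ring should secure.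

Step 8
Reactants: 15 trans,trans dithianyl lactone
Product: 16 (3R,4R,5R)-4-[4-(allyloxy)-3-methoxybenzoyl]-3-[3-methoxy-4-(triisopropylsilyloxy)benzyl]-5-[(1R,2S,5R)-menthyloxy]dihydrofuran-2(3H)-one
Conditions: MeI, CaCO3, MeCN/H2O, 45 °C
Reagents that add atoms: water, O
Why: Alkylative dithioacetal hydrolysis: S-methylation makes sulfur a leaving group and water captures the aryl-stabilised thionium ion, under near-neutral conditions without heavy-metal salt or oxidant, so that the allyl ether, the acetal and the two ring stereocentres are left alone.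

Step 9
Reactants: 16 keto acetal lactone
Product: 17 (2R,3R)-2-{[4-(allyloxy)-3-methoxyphenyl](hydroxy)methyl}-3-[3-methoxy-4-(triisopropylsilyloxy)benzyl]butane-1,4-diol (both carbinol epimers)
Conditions: LiAlH4, THF, 0 °C; Na2SO4·10H2O quench
Reagents that add atoms: none
Why: Exhaustive hydride reduction turns the ketone into the carbinol and the acetal lactone into the 1,4-diol with loss of menthol, so the acetal carbon ends as the future C3 hydroxymethyl group and the carbonyl carbon as C5; both carbinol epimers are carried on because that centre is ionised next.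

Step 10
Reactants: 17 triol
Product: 18 [(2S,3R,4R)-2-[4-(allyloxy)-3-methoxyphenyl]-4-[3-methoxy-4-(triisopropylsilyloxy)benzyl]oxolan-3-yl]methanol
Conditions: camphor-10-sulfonic acid (C10H16O4S, cat.), CH2Cl2, 0 °C → rt; Et3N quench
Reagents that add atoms: none
Why: Acid-catalysed dehydrative cycloetherification (SN1): the para-alkoxybenzylic carbinol ionises and the primary hydroxyl on the benzyl-bearing carbon closes the five-membered ring (the other primary hydroxyl could only form an oxetane), C2 being set under reversible conditions with the aryl group trans to the C3 substituent while C3 and C4 are untouched.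

Step 11
Reactants: 18 oxolane alcohol
Product: 19 (2S,3R,4R)-2-[4-(allyloxy)-3-methoxyphenyl]-3-[(tert-butyldimethylsilyloxy)methyl]-4-[3-methoxy-4-(triisopropylsilyloxy)benzyl]oxolane
Conditions: TBSCl, imidazole, DMF, rt
Reagents that add atoms: tert-butyldimethylsilyl chloride, CC(C)(C)[Si](C)(C)Cl
Why: Imidazole-promoted silylation of the only free hydroxyl, so that the later boron enolisation meets no protic group.

Step 12
Reactants: 19 allyl ether
Product: 20 4-{(2S,3R,4R)-3-[(tert-butyldimethylsilyloxy)methyl]-4-[3-methoxy-4-(triisopropylsilyloxy)benzyl]oxolan-2-yl}-2-methoxyphenol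
Conditions: Pd(PPh3)4 (cat.), morpholine, THF, rt
Reagents that add atoms: none
Why: Tsuji–Trost-type deallylation: zerovalent palladium ionises the allyl aryl ether and morpholine takes up the allyl group, which frees the ring B phenol while the silyl ethers and the oxolane stay intact.

Step 13
Reactants: 20 ring B phenol; 21 (R)-4-benzyl-3-(chloroacetyl)oxazolidin-2-one
Product: 22 (R)-4-benzyl-3-{2-[4-((2S,3R,4R)-3-[(tert-butyldimethylsilyloxy)methyl]-4-[3-methoxy-4-(triisopropylsilyloxy)benzyl]oxolan-2-yl)-2-methoxyphenoxy]acetyl}oxazolidin-2-one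
Conditions: K2CO3, acetone, 45 °C
Reagents that add atoms: none
Why: Williamson etherification: the ring B phenoxide displaces chloride from the activated α-chloro imide by SN2, installing the glycolate unit with its chiral auxiliary in one operation.

Step 14
Reactants: 22 aryloxyacetyl imide; 10 3-methoxy-4-(triisopropylsilyloxy)benzaldehyde
Product: 24 (R)-4-benzyl-3-[(2R,3S)-3-hydroxy-3-[3-methoxy-4-(triisopropylsilyloxy)phenyl]-2-(ring B aryloxy)propanoyl]oxazolidin-2-one, ring B aryloxy being the phenoxy group of 20, via dibutylboron enolate 23 (not isolated)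
Conditions: Bu2BOTf, i-Pr2NEt, CH2Cl2, −78 → 0 °C; then 10, −78 → 0 °C; NaH2PO4/Na2HPO4 buffer (pH 7), MeOH, H2O2, 0 °C
Reagents that add atoms: none
Why: Evans syn-aldol: the Z dibutylboron enolate 23 adds to the aldehyde through a closed Zimmerman–Traxler transition state on the enolate face remote from the benzyl group of the (R)-auxiliary, which sets both new centres as (2R,3S), the syn arrangement that corresponds to the threo (7''S,8''S) side chain.

Step 15
Reactants: 24 aldol adduct
Product: 25 (1S,2S)-1-[3-methoxy-4-(triisopropylsilyloxy)phenyl]-2-{4-[(2S,3R,4R)-3-[(tert-butyldimethylsilyloxy)methyl]-4-[3-methoxy-4-(triisopropylsilyloxy)benzyl]oxolan-2-yl]-2-methoxyphenoxy}propane-1,3-diol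
Conditions: LiBH4, MeOH (1 equiv), THF, 0 °C
Reagents that add atoms: none
Why: Reductive cleavage of the N-acyl oxazolidinone by LiBH4 delivers the primary alcohol and releases the auxiliary without touching the two carbinol centres or the silyl ethers.

Step 16
Reactants: 25 tris-silyl ether
Product: 26 (1S,2S)-1-(4-hydroxy-3-methoxyphenyl)-2-{4-[(2S,3R,4R)-4-(4-hydroxy-3-methoxybenzyl)-3-(hydroxymethyl)oxolan-2-yl]-2-methoxyphenoxy}propane-1,3-diol (target)
Conditions: Bu4NF, AcOH, THF, 0 °C → rt
Reagents that add atoms: none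
Why: Fluoride-driven Si–O cleavage removes the two aryl silyl ethers and the primary silyl ether, with acetic acid buffering the phenoxides so that the para-hydroxybenzylic carbinol is not lost through quinone methide formation.

Compound list
1 | furfural | O=Cc1ccco1 | starting material
2 | 5-hydroxyfuran-2(5H)-one (racemic) | O=C1C=CC(O)O1 | intermediate
3 | (−)-menthol, (1R,2S,5R)-2-isopropyl-5-methylcyclohexan-1-ol | CC(C)[C@@H]1CC[C@@H](C)C[C@H]1O | starting material
4 | (5S)-5-[(1R,2S,5R)-menthyloxy]furan-2(5H)-one | O=C1C=C[C@@H](O[C@@H]2C[C@H](C)CC[C@H]2C(C)C)O1 | intermediate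
5 | (5R)-5-[(1R,2S,5R)-menthyloxy]furan-2(5H)-one | O=C1C=C[C@H](O[C@@H]2C[C@H](C)CC[C@H]2C(C)C)O1 | intermediate
6 | 4-(allyloxy)-3-methoxybenzaldehyde | COc1cc(C=O)ccc1OCC=C | starting material
7 | propane-1,3-dithiol | SCCCS | starting material
8 | 2-[4-(allyloxy)-3-methoxyphenyl]-1,3-dithiane | COc1cc(C2SCCCS2)ccc1OCC=C | intermediate
9 | vanillin | COc1cc(C=O)ccc1O | starting material
10 | 3-methoxy-4-(triisopropylsilyloxy)benzaldehyde | COc1cc(C=O)ccc1O[Si](C(C)C)(C(C)C)C(C)C | intermediate
11 | [3-methoxy-4-(triisopropylsilyloxy)phenyl]methanol | COc1cc(CO)ccc1O[Si](C(C)C)(C(C)C)C(C)C | intermediate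
12 | 3-methoxy-4-(triisopropylsilyloxy)benzyl bromide | COc1cc(CBr)ccc1O[Si](C(C)C)(C(C)C)C(C)C | intermediate
13 | 2-lithio-2-[4-(allyloxy)-3-methoxyphenyl]-1,3-dithiane | COc1cc(C2([Li])SCCCS2)ccc1OCC=C | intermediate
14 | lithium (4R,5R)-4-{2-[4-(allyloxy)-3-methoxyphenyl]-1,3-dithian-2-yl}-5-[(1R,2S,5R)-menthyloxy]-4,5-dihydrofuran-2-olate | [Li]OC1=C[C@@H](C2(SCCCS2)c3ccc(OCC=C)c(OC)c3)[C@H](O[C@@H]4C[C@H](C)CC[C@H]4C(C)C)O1 | intermediate
15 | (3R,4R,5R)-4-{2-[4-(allyloxy)-3-methoxyphenyl]-1,3-dithian-2-yl}-3-[3-methoxy-4-(triisopropylsilyloxy)benzyl]-5-[(1R,2S,5R)-menthyloxy]dihydrofuran-2(3H)-one | COc1cc(C[C@H]2C(=O)O[C@@H](O[C@@H]3C[C@H](C)CC[C@H]3C(C)C)[C@@H]2C4(SCCCS4)c5ccc(OCC=C)c(OC)c5)ccc1O[Si](C(C)C)(C(C)C)C(C)C | intermediate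
16 | (3R,4R,5R)-4-[4-(allyloxy)-3-methoxybenzoyl]-3-[3-methoxy-4-(triisopropylsilyloxy)benzyl]-5-[(1R,2S,5R)-menthyloxy]dihydrofuran-2(3H)-one | COc1cc(C[C@H]2C(=O)O[C@@H](O[C@@H]3C[C@H](C)CC[C@H]3C(C)C)[C@@H]2C(=O)c4ccc(OCC=C)c(OC)c4)ccc1O[Si](C(C)C)(C(C)C)C(C)C | intermediate
17 | (2R,3R)-2-{[4-(allyloxy)-3-methoxyphenyl](hydroxy)methyl}-3-[3-methoxy-4-(triisopropylsilyloxy)benzyl]butane-1,4-diol, carbinol epimers | COc1cc(C[C@@H](CO)[C@H](CO)C(O)c2ccc(OCC=C)c(OC)c2)ccc1O[Si](C(C)C)(C(C)C)C(C)C | intermediate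
18 | [(2S,3R,4R)-2-[4-(allyloxy)-3-methoxyphenyl]-4-[3-methoxy-4-(triisopropylsilyloxy)benzyl]oxolan-3-yl]methanol | COc1cc(C[C@H]2CO[C@H](c3ccc(OCC=C)c(OC)c3)[C@H]2CO)ccc1O[Si](C(C)C)(C(C)C)C(C)C | intermediate
19 | (2S,3R,4R)-2-[4-(allyloxy)-3-methoxyphenyl]-3-[(tert-butyldimethylsilyloxy)methyl]-4-[3-methoxy-4-(triisopropylsilyloxy)benzyl]oxolane | COc1cc(C[C@H]2CO[C@H](c3ccc(OCC=C)c(OC)c3)[C@H]2CO[Si](C)(C)C(C)(C)C)ccc1O[Si](C(C)C)(C(C)C)C(C)C | intermediate
20 | 4-{(2S,3R,4R)-3-[(tert-butyldimethylsilyloxy)methyl]-4-[3-methoxy-4-(triisopropylsilyloxy)benzyl]oxolan-2-yl}-2-methoxyphenol | COc1cc(C[C@H]2CO[C@H](c3ccc(O)c(OC)c3)[C@H]2CO[Si](C)(C)C(C)(C)C)ccc1O[Si](C(C)C)(C(C)C)C(C)C | intermediate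
21 | (R)-4-benzyl-3-(chloroacetyl)oxazolidin-2-one | ClCC(=O)N1[C@H](Cc2ccccc2)COC1=O | starting material
22 | (R)-4-benzyl-3-(aryloxyacetyl)oxazolidin-2-one, aryloxy being the phenoxy group of 20 | COc1cc(C[C@H]2CO[C@H](c3ccc(OCC(=O)N4[C@H](Cc5ccccc5)COC4=O)c(OC)c3)[C@H]2CO[Si](C)(C)C(C)(C)C)ccc1O[Si](C(C)C)(C(C)C)C(C)C | intermediate
23 | Z dibutylboron enolate of 22 | COc1cc(C[C@H]2CO[C@H](c3ccc(O\C=C(/OB(CCCC)CCCC)N4[C@H](Cc5ccccc5)COC4=O)c(OC)c3)[C@H]2CO[Si](C)(C)C(C)(C)C)ccc1O[Si](C(C)C)(C(C)C)C(C)C | intermediate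
24 | (R)-4-benzyl-3-[(2R,3S)-2-aryloxy-3-hydroxy-3-[3-methoxy-4-(triisopropylsilyloxy)phenyl]propanoyl]oxazolidin-2-one, aryloxy being the phenoxy group of 20 | COc1cc(C[C@H]2CO[C@H](c3ccc(O[C@@H](C(=O)N4[C@H](Cc5ccccc5)COC4=O)[C@@H](O)c6ccc(O[Si](C(C)C)(C(C)C)C(C)C)c(OC)c6)c(OC)c3)[C@H]2CO[Si](C)(C)C(C)(C)C)ccc1O[Si](C(C)C)(C(C)C)C(C)C | intermediate
25 | (1S,2S)-1-[3-methoxy-4-(triisopropylsilyloxy)phenyl]-2-{4-[(2S,3R,4R)-3-[(tert-butyldimethylsilyloxy)methyl]-4-[3-methoxy-4-(triisopropylsilyloxy)benzyl]oxolan-2-yl]-2-methoxyphenoxy}propane-1,3-diol | COc1cc(C[C@H]2CO[C@H](c3ccc(O[C@@H](CO)[C@@H](O)c4ccc(O[Si](C(C)C)(C(C)C)C(C)C)c(OC)c4)c(OC)c3)[C@H]2CO[Si](C)(C)C(C)(C)C)ccc1O[Si](C(C)C)(C(C)C)C(C)C | intermediate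
26 | (1S,2S)-1-(4-hydroxy-3-methoxyphenyl)-2-{4-[(2S,3R,4R)-4-(4-hydroxy-3-methoxybenzyl)-3-(hydroxymethyl)oxolan-2-yl]-2-methoxyphenoxy}propane-1,3-diol | COc1cc(C[C@H]2CO[C@H](c3ccc(O[C@@H](CO)[C@@H](O)c4ccc(O)c(OC)c4)c(OC)c3)[C@H]2CO)ccc1O | target

Total step count: 16. Longest linear sequence: 13 steps (vanillin 9 through steps 4–16 to 26).

Steps most likely to fail

Step 7. The benzylation of enolate 14 may lose out to proton transfer or to decay of the electron-rich bromide, and the second facial selection may erode when both events share one flask. The fallback separates the two bond formations. It sets out from 5 and 8: anion 13 is added to 5 as before, but the enolate is protonated with NH4Cl, and the conjugate adduct (4R,5R)-4-{2-[4-(allyloxy)-3-methoxyphenyl]-1,3-dithian-2-yl}-5-[(1R,2S,5R)-menthyloxy]dihydrofuran-2(3H)-one F1 is isolated and purified. Enolate 14 is then regenerated from F1 with LiN(i-Pr)2 in THF/DMPU at −78 °C and alkylated with freshly prepared 12, anti to the dithianyl group. The fallback returns to the route at 15.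

Step 8. S-Methylation at the congested aryl dithiane may stall, and long heating may epimerise the centre next to the new ketone or open the keto acetal lactone. The fallback reverses the order of reduction and unmasking and sets out from 15. LiAlH4 in THF at 0 °C reduces the acetal lactone with loss of menthol to (2R,3R)-2-{2-[4-(allyloxy)-3-methoxyphenyl]-1,3-dithian-2-yl}-3-[3-methoxy-4-(triisopropylsilyloxy)benzyl]butane-1,4-diol F2. The dithiane is then cleaved oxidatively with PhI(OCOCF3)2 in MeCN/H2O at 0 °C to (2R,3R)-1-[4-(allyloxy)-3-methoxyphenyl]-2-(hydroxymethyl)-3-[3-methoxy-4-(triisopropylsilyloxy)benzyl]-4-hydroxybutan-1-one F3. This keto diol is reduced at once with NaBH4 in MeOH at 0 °C. The fallback returns to the route at 17.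

Step 10. Ionisation of the benzylic carbinol may be followed by capture of the cation by ring A in a six-membered Friedel–Crafts closure, or ring closure may be incompletely trans-selective at C2. The fallback makes ring B a stronger donor before cyclising, so that much weaker acid suffices, and sets out from 17. Deallylation with Pd(PPh3)4 and morpholine gives (2R,3R)-2-[hydroxy(4-hydroxy-3-methoxyphenyl)methyl]-3-[3-methoxy-4-(triisopropylsilyloxy)benzyl]butane-1,4-diol F4. The free para-hydroxybenzylic carbinol should cyclise with pyridinium p-toluenesulfonate (C12H13NO3S, cat.) in CH2Cl2 at rt to 4-{(2S,3R,4R)-3-(hydroxymethyl)-4-[3-methoxy-4-(triisopropylsilyloxy)benzyl]oxolan-2-yl}-2-methoxyphenol F5. Phenol-selective alkylation with 21 (K2CO3, acetone) gives (R)-4-benzyl-3-{2-[4-((2S,3R,4R)-3-(hydroxymethyl)-4-[3-methoxy-4-(triisopropylsilyloxy)benzyl]oxolan-2-yl)-2-methoxyphenoxy]acetyl}oxazolidin-2-one F6. Silylation of its primary hydroxyl with TBSCl and imidazole completes the detour. The fallback returns to the route at 22.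

Further compounds
F1 | step 7 | (4R,5R)-4-{2-[4-(allyloxy)-3-methoxyphenyl]-1,3-dithian-2-yl}-5-[(1R,2S,5R)-menthyloxy]dihydrofuran-2(3H)-one | O=C1C[C@@H](C2(SCCCS2)c3ccc(OCC=C)c(OC)c3)[C@H](O[C@@H]4C[C@H](C)CC[C@H]4C(C)C)O1
F2 | step 8 | (2R,3R)-2-{2-[4-(allyloxy)-3-methoxyphenyl]-1,3-dithian-2-yl}-3-[3-methoxy-4-(triisopropylsilyloxy)benzyl]butane-1,4-diol | COc1cc(C[C@@H](CO)[C@H](CO)C2(SCCCS2)c3ccc(OCC=C)c(OC)c3)ccc1O[Si](C(C)C)(C(C)C)C(C)C
F3 | step 8 | (2R,3R)-1-[4-(allyloxy)-3-methoxyphenyl]-2-(hydroxymethyl)-3-[3-methoxy-4-(triisopropylsilyloxy)benzyl]-4-hydroxybutan-1-one | COc1cc(C[C@@H](CO)[C@H](CO)C(=O)c2ccc(OCC=C)c(OC)c2)ccc1O[Si](C(C)C)(C(C)C)C(C)C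
F4 | step 10 | (2R,3R)-2-[hydroxy(4-hydroxy-3-methoxyphenyl)methyl]-3-[3-methoxy-4-(triisopropylsilyloxy)benzyl]butane-1,4-diol, carbinol epimers | COc1cc(C[C@@H](CO)[C@H](CO)C(O)c2ccc(O)c(OC)c2)ccc1O[Si](C(C)C)(C(C)C)C(C)C
F5 | step 10 | 4-{(2S,3R,4R)-3-(hydroxymethyl)-4-[3-methoxy-4-(triisopropylsilyloxy)benzyl]oxolan-2-yl}-2-methoxyphenol | COc1cc(C[C@H]2CO[C@H](c3ccc(O)c(OC)c3)[C@H]2CO)ccc1O[Si](C(C)C)(C(C)C)C(C)C
F6 | step 10 | (R)-4-benzyl-3-{2-[4-((2S,3R,4R)-3-(hydroxymethyl)-4-[3-methoxy-4-(triisopropylsilyloxy)benzyl]oxolan-2-yl)-2-methoxyphenoxy]acetyl}oxazolidin-2-one | COc1cc(C[C@H]2CO[C@H](c3ccc(OCC(=O)N4[C@H](Cc5ccccc5)COC4=O)c(OC)c3)[C@H]2CO)ccc1O[Si](C(C)C)(C(C)C)C(C)C
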